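**Retrosynthetic overview**
1. The target is a (2R,3S)-trans-3-arylnaringenin (rings A, C, B; atoms O1, C2, C3, C4). Its C3 substituent is ring E, the 4-hydroxyphenyl ring of an apigenin unit (benzo ring D, pyrone ring F). The end game is loss of one temporary carbon from C3 as CO2, then hydrogenolysis of five benzyl ethers.
2. Key disconnection: ring C is opened at O1–C2 and C3–C4. This gives a ring A salicylaldehyde (O1 and the C4 carbon stand ortho on ring A) and a C2=C3 alkene carrying rings B and E. In the forward sense this is a carbene-catalysed oxidative [4+2] annulation (oxa-Michael addition, then C-acylation).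
3. Enabling feature: the phenolic oxygen of ring E stands ortho to the ring E–C3 bond, and C3 ends up alpha to the C4 ketone. A one-carbon C=O bridge from that oxygen to C3 gives a benzofuran-2(3H)-one. C2=C3 then becomes a 3-arylidene lactone (C2 electrophilic, C3 a latent enolate), the ring E phenol is masked, and the bridge carbon later sits in a beta-keto acid and leaves by itself.
4. Alkene partner: Knoevenagel condensation of the benzofuranone with 4-(benzyloxy)benzaldehyde. The benzofuranone comes from a 3'-iodoflavone by zinc enolate arylation and acid lactonisation. The flavone comes from phloroacetophenone and 4-hydroxy-3-iodobenzaldehyde through the chalcone.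
5. Order of ring formation: pyrone ring F, temporary lactone ring, ring C (key step). The lactone ring is then opened and its carbon lost.

Key step: step 9

Assumption: the sense of induction of the aminoindanol-derived carbene cannot be derived from a close analogue, so it is to be established at C2 in a scouting run, both enantiomers of the salt being commercially available.

**Step 1**
Reactants: 1 2',4',6'-trihydroxyacetophenone
Product: 2 2',4'-bis(benzyloxy)-6'-hydroxyacetophenone
Conditions: BnBr (2.05 equiv), K2CO3 (2.2 equiv), DMF, 25 to 60 °C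
Reagents that add atoms: benzyl bromide, BrCc1ccccc1
Why: Williamson ether synthesis in which two phenols react, while the hydroxyl that is hydrogen-bonded to the acetyl carbonyl is left, so that two equivalents of benzyl bromide stop at the dibenzyl ether.

**Step 2**
Reactants: 3 4-hydroxy-3-iodobenzaldehyde
Product: 4 3-iodo-4-(methoxymethoxy)benzaldehyde
Conditions: MOMCl (1.2 equiv), K2CO3 (1.5 equiv), acetone, 0 to 25 °C
Reagents that add atoms: chloromethyl methyl ether, COCCl
Why: Williamson-type protection of the phenol as its MOM acetal, which is stable to the bases of steps 3 to 5 and orthogonal to the benzyl ethers.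

**Step 3**
Reactants: 2 2',4'-bis(benzyloxy)-6'-hydroxyacetophenone; 4 3-iodo-4-(methoxymethoxy)benzaldehyde
Product: 5 (E)-1-[2,4-bis(benzyloxy)-6-hydroxyphenyl]-3-[3-iodo-4-(methoxymethoxy)phenyl]prop-2-en-1-one
Conditions: KOH (50 % aq), EtOH, 25 °C; then 1 M HCl to pH 6
Reagents that add atoms: none
Why: Claisen–Schmidt condensation of the methyl ketone with a non-enolisable aldehyde, in which E1cB dehydration gives the (E)-chalcone.

**Step 4**
Reactants: 5 (E)-chalcone
Product: 7 5,7-bis(benzyloxy)-2-[3-iodo-4-(methoxymethoxy)phenyl]-4H-chromen-4-one, via flavanone 6 (not isolated)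
Conditions: I2 (1.1 equiv), pyridine, 100 °C
Reagents that add atoms: none
Why: Base-promoted oxa-Michael closure of the 2'-hydroxychalcone to flavanone 6 and iodine-mediated dehydrogenation (alpha-iodination, loss of HI), a non-acidic form of the chalcone-to-flavone oxidative cyclisation that spares the MOM acetal.

**Step 5**
Reactants: 7 3'-iodoflavone; 8 (2-tert-butoxy-2-oxoethyl)zinc bromide
Product: 9 tert-butyl 2-{5-[5,7-bis(benzyloxy)-4-oxo-4H-chromen-2-yl]-2-(methoxymethoxy)phenyl}acetate
Conditions: 8 (1.5 equiv), Pd(dba)2 (5 mol %), P(t-Bu)3 (5 mol %), THF, 25 to 60 °C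
Reagents that add atoms: none
Why: Negishi-type alpha-arylation of a Reformatsky reagent under zerovalent palladium catalysis, in which the mild zinc enolate couples with the aryl iodide and leaves the chromone carbonyl, the acetal and the benzyl ethers untouched.

**Step 6**
Reactants: 9 tert-butyl arylacetate
Product: 11 5-[5,7-bis(benzyloxy)-4-oxo-4H-chromen-2-yl]-1-benzofuran-2(3H)-one, via hydroxy acid 10 (not isolated)
Conditions: CF3CO2H/CH2Cl2 (1:4), 0 to 25 °C
Reagents that add atoms: none
Why: Acidolysis of the tert-butyl ester and the MOM acetal gives hydroxy acid 10, which closes by acid-catalysed lactonisation to the five-membered aryl lactone, while aryl benzyl ethers should survive trifluoroacetic acid at room temperature.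

**Step 7**
Reactants: 11 benzofuranone; 12 4-(benzyloxy)benzaldehyde
Product: 13 (E)-3-[4-(benzyloxy)benzylidene]-5-[5,7-bis(benzyloxy)-4-oxo-4H-chromen-2-yl]-1-benzofuran-2(3H)-one
Conditions: piperidine (10 mol %), AcOH (10 mol %), 4 Å MS, toluene, 60 °C
Reagents that add atoms: none
Why: Knoevenagel condensation of the acidic lactone CH2 with the aromatic aldehyde, in which the (E)-alkene is the usual product and the geometry is of no consequence because the addition in step 9 is reversible.

**Step 8**
Reactants: 14 2,4,6-trihydroxybenzaldehyde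
Product: 15 2,4-bis(benzyloxy)-6-hydroxybenzaldehyde
Conditions: BnBr (2.05 equiv), K2CO3 (2.2 equiv), DMF, 25 °C
Reagents that add atoms: benzyl bromide, BrCc1ccccc1
Why: Williamson ether synthesis that stops at the dibenzyl ether because the last hydroxyl is hydrogen-bonded to the formyl group, which leaves exactly the oxygen that becomes O1.

**Step 9**
Reactants: 13 (E)-3-arylidenebenzofuranone; 15 2,4-bis(benzyloxy)-6-hydroxybenzaldehyde
Product: 18 (2'S,3R)-5',7'-bis(benzyloxy)-2'-[4-(benzyloxy)phenyl]-5-[5,7-bis(benzyloxy)-4-oxo-4H-chromen-2-yl]spiro[1-benzofuran-3,3'-chromane]-2,4'-dione, via acyl azolium phenoxide 16 (not isolated), via lactone enolate 17 (not isolated)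
Conditions: 15 (1.2 equiv), cis-2-mesityl-5a,10b-dihydro-4H,6H-indeno[2,1-b][1,2,4]triazolo[4,3-d][1,4]oxazin-2-ium tetrafluoroborate (20 mol %, the antipode that gives the (2'S,3R)-spirolactone), K2CO3 (40 mol %), 3,3',5,5'-tetra-tert-butyl-4,4'-diphenoquinone (1.2 equiv), 4 Å MS, THF, 25 °C
Reagents that add atoms: none
Why: Proposed new method: the carbene adds to aldehyde 15, the Breslow intermediate is oxidised by the diphenoquinone and deprotonated to the azolium-bound phenoxide 16, whose O1 adds reversibly to the electrophilic benzylidene carbon (future C2) of 13 to give lactone enolate 17, whose C3 then attacks the acyl azolium carbon (future C4) and expels the carbene. The closest known reaction types are the carbene-catalysed oxidative formal [4+2] annulation of salicylaldehydes with activated ketones through the same azolium phenoxide, the C-acylation of benzofuranone enolates (Black rearrangement) and oxa-Michael-initiated spiroannulations of 3-ylidene lactones, and what is new is a C=C acceptor in place of a C=O acceptor. Ring C is closed, after the intermolecular oxa-Michael step, by a 6-exo-trig addition–elimination of the enolate carbon at the acyl carbon. C2 is controlled by the chiral carbene, because the oxa-Michael step is reversible and the irreversible acylation, in which the aminoindanol backbone is bonded directly to C4, selects one C2 epimer of 17 (Curtin–Hammett situation), while the spiro centre C3 follows from C2 through allylic strain in the planar enolate (C2–H in the enolate plane, ring B anti to the incoming acyl carbon), which should place ring E trans to ring B. The step needs regioselectivity (O1 to C2, C4 to C3), which the polarity of the arylidene lactone fixes, preference for oxidation over a Stetter addition, which fast electron transfer from the electron-rich Breslow intermediate to the quinone should secure, and closure by O1 alone, which is secured because the ring E oxygen is tied up in the lactone and all other phenols are benzylated. The quaternary C3 of 18 carries no hydrogen, so that C2 cannot be lost by a retro-oxa-Michael reaction once the ring is closed.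

**Step 10**
Reactants: 18 spirolactone
Product: 20 (2R,3S)-5,7-bis(benzyloxy)-2-[4-(benzyloxy)phenyl]-3-{5-[5,7-bis(benzyloxy)-4-oxo-4H-chromen-2-yl]-2-hydroxyphenyl}chroman-4-one, via beta-keto acid 19 (not isolated)
Conditions: LiOH (3 equiv), THF/H2O, 0 °C; then 1 M HCl to pH 2, 40 °C
Reagents that add atoms: none
Why: Saponification of the strained aryl lactone and decarboxylation of beta-keto acid 19 on acidification (ketonic cleavage of a beta-keto ester); C3 carries no hydrogen during the basic phase, so C2 cannot be lost, and ketonisation of the enol with acid-catalysed equilibration at C3 should give the diequatorial 2,3-trans (2R,3S) isomer under control by C2.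

**Step 11**
Reactants: 20 penta-O-benzyl biflavonoid
Product: 21 (2R,3S)-5,7-dihydroxy-3-[5-(5,7-dihydroxy-4-oxo-4H-chromen-2-yl)-2-hydroxyphenyl]-2-(4-hydroxyphenyl)chroman-4-one
Conditions: H2 (1 atm), Pd/C (10 wt %), EtOAc/MeOH, 25 °C
Reagents that add atoms: none
Why: Hydrogenolysis of five aryl benzyl ethers under neutral conditions, which should touch neither the base-labile stereocentres C2 and C3 nor the pyrone double bond of ring F.

**Compound list**
1 | 2',4',6'-trihydroxyacetophenone | CC(=O)c1c(O)cc(O)cc1O | starting material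
2 | 2',4'-bis(benzyloxy)-6'-hydroxyacetophenone | CC(=O)c1c(O)cc(OCc2ccccc2)cc1OCc1ccccc1 | intermediate
3 | 4-hydroxy-3-iodobenzaldehyde | O=Cc1ccc(O)c(I)c1 | starting material
4 | 3-iodo-4-(methoxymethoxy)benzaldehyde | O=Cc1ccc(OCOC)c(I)c1 | intermediate
5 | (E)-1-[2,4-bis(benzyloxy)-6-hydroxyphenyl]-3-[3-iodo-4-(methoxymethoxy)phenyl]prop-2-en-1-one | O=C(/C=C/c1ccc(OCOC)c(I)c1)c1c(O)cc(OCc2ccccc2)cc1OCc1ccccc1 | intermediate
6 | racemic 5,7-bis(benzyloxy)-2-[3-iodo-4-(methoxymethoxy)phenyl]chroman-4-one (not isolated) | O=C1CC(c2ccc(OCOC)c(I)c2)Oc2cc(OCc3ccccc3)cc(OCc3ccccc3)c12 | intermediate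
7 | 5,7-bis(benzyloxy)-2-[3-iodo-4-(methoxymethoxy)phenyl]-4H-chromen-4-one | O=c1cc(-c2ccc(OCOC)c(I)c2)oc2cc(OCc3ccccc3)cc(OCc3ccccc3)c12 | intermediate
8 | (2-tert-butoxy-2-oxoethyl)zinc bromide | CC(C)(C)OC(=O)C[Zn]Br | starting material
9 | tert-butyl 2-{5-[5,7-bis(benzyloxy)-4-oxo-4H-chromen-2-yl]-2-(methoxymethoxy)phenyl}acetate | CC(C)(C)OC(=O)Cc1cc(-c2cc(=O)c3c(OCc4ccccc4)cc(OCc4ccccc4)cc3o2)ccc1OCOC | intermediate
10 | 2-{5-[5,7-bis(benzyloxy)-4-oxo-4H-chromen-2-yl]-2-hydroxyphenyl}acetic acid (not isolated) | OC(=O)Cc1cc(-c2cc(=O)c3c(OCc4ccccc4)cc(OCc4ccccc4)cc3o2)ccc1O | intermediate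
11 | 5-[5,7-bis(benzyloxy)-4-oxo-4H-chromen-2-yl]-1-benzofuran-2(3H)-one | O=C1Cc2cc(-c3cc(=O)c4c(OCc5ccccc5)cc(OCc5ccccc5)cc4o3)ccc2O1 | intermediate
12 | 4-(benzyloxy)benzaldehyde | O=Cc1ccc(OCc2ccccc2)cc1 | starting material
13 | (E)-3-[4-(benzyloxy)benzylidene]-5-[5,7-bis(benzyloxy)-4-oxo-4H-chromen-2-yl]-1-benzofuran-2(3H)-one | O=C1Oc2ccc(-c3cc(=O)c4c(OCc5ccccc5)cc(OCc5ccccc5)cc4o3)cc2/C1=C\c1ccc(OCc2ccccc2)cc1 | intermediate
14 | 2,4,6-trihydroxybenzaldehyde | O=Cc1c(O)cc(O)cc1O | starting material
15 | 2,4-bis(benzyloxy)-6-hydroxybenzaldehyde | O=Cc1c(O)cc(OCc2ccccc2)cc1OCc1ccccc1 | intermediate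
16 | acyl azolium phenoxide: zwitterion in which the carbene carbon of the catalyst is bonded to the acyl carbon of oxidised 15 (not isolated; catalyst drawn without its configuration here and in 17) | C1C(C(c2ccccc21)n3c(C(=O)c6c([O-])cc(OCc7ccccc7)cc6OCc6ccccc6)[n+](-c4c(C)cc(C)cc4C)nc3C5)O5 | intermediate
17 | lactone enolate: oxa-Michael adduct of 16 to 13, O1–C2 bond formed, azolium still on the acyl carbon (not isolated) | C1C(C(c2ccccc21)n3c(C(=O)c6c(O[C@@H](c7ccc(OCc8ccccc8)cc7)C7=C([O-])Oc8ccc(-c9cc(=O)c1c(OCc2ccccc2)cc(OCc2ccccc2)cc1o9)cc87)cc(OCc7ccccc7)cc6OCc6ccccc6)[n+](-c4c(C)cc(C)cc4C)nc3C5)O5 | intermediate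
18 | (2'S,3R)-5',7'-bis(benzyloxy)-2'-[4-(benzyloxy)phenyl]-5-[5,7-bis(benzyloxy)-4-oxo-4H-chromen-2-yl]spiro[1-benzofuran-3,3'-chromane]-2,4'-dione | O=C1c2c(OCc3ccccc3)cc(OCc3ccccc3)cc2O[C@@H](c2ccc(OCc3ccccc3)cc2)[C@@]21c1cc(-c3cc(=O)c4c(OCc5ccccc5)cc(OCc5ccccc5)cc4o3)ccc1OC2=O | intermediate
19 | (2S,3R)-5,7-bis(benzyloxy)-2-[4-(benzyloxy)phenyl]-3-{5-[5,7-bis(benzyloxy)-4-oxo-4H-chromen-2-yl]-2-hydroxyphenyl}-4-oxochromane-3-carboxylic acid (not isolated) | O=C1c2c(OCc3ccccc3)cc(OCc3ccccc3)cc2O[C@@H](c2ccc(OCc3ccccc3)cc2)[C@]1(C(=O)O)c1cc(-c2cc(=O)c3c(OCc4ccccc4)cc(OCc4ccccc4)cc3o2)ccc1O | intermediate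
20 | (2R,3S)-5,7-bis(benzyloxy)-2-[4-(benzyloxy)phenyl]-3-{5-[5,7-bis(benzyloxy)-4-oxo-4H-chromen-2-yl]-2-hydroxyphenyl}chroman-4-one | O=C1c2c(OCc3ccccc3)cc(OCc3ccccc3)cc2O[C@@H](c2ccc(OCc3ccccc3)cc2)[C@@H]1c1cc(-c2cc(=O)c3c(OCc4ccccc4)cc(OCc4ccccc4)cc3o2)ccc1O | intermediate
21 | (2R,3S)-5,7-dihydroxy-3-[5-(5,7-dihydroxy-4-oxo-4H-chromen-2-yl)-2-hydroxyphenyl]-2-(4-hydroxyphenyl)chroman-4-one | O=C1c2c(O)cc(O)cc2O[C@@H](c2ccc(O)cc2)[C@@H]1c1cc(-c2cc(=O)c3c(O)cc(O)cc3o2)ccc1O | target

**Total step count:** 11
**Longest linear sequence:** 9 steps (steps 2, 3, 4, 5, 6, 7, 9, 10, 11, from 3)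

**Three steps most likely to fail**

First, step 9.
- What may go wrong: slow formation of the Breslow intermediate at the doubly ortho-substituted aldehyde; sluggish oxa-Michael addition of the weakly nucleophilic azolium-bound phenoxide to the donor-substituted benzylidene carbon; self-esterification of the acyl azolium; one-electron oxidation of the lactone enolate by the quinone; poor facial selectivity in the ring closure.
- Fallback: it sets out from 13 and 15 and still makes both bonds in one operation, but at the aldehyde oxidation level and with non-covalent activation. A domino oxa-Michael/aldol reaction under a quinine-derived bifunctional squaramide, a known reaction type of salicylaldehydes with electron-poor alkenes, should give the spirocyclic 4'-hydroxychromane F1. Oxidation with Dess–Martin periodinane in CH2Cl2 then erases the carbinol centre and comes back to the route at 18.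

Second, step 10.
- What may go wrong: retro-Claisen cleavage of the C3–C4 bond by hydroxide, attack of hydroxide on pyrone ring F, and incomplete equilibration at C3 after loss of CO2.
- Fallback: it sets out from 18 and avoids both aqueous base and the separate unmasking step. The lactone is opened with sodium benzyloxide (BnOH, NaH, THF, −20 °C) and the liberated ring E phenoxide is capped in the same flask with BnBr. This gives the benzyl ester benzyl ether F2. Hydrogenolysis (H2, Pd/C, EtOAc/MeOH) then removes all seven benzyl groups to give the free beta-keto acid F3, which should lose CO2 under neutral conditions and come back to the route at 21. A short stay in dilute AcOH would complete the equilibration to the trans isomer.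

Third, step 5.
- What may go wrong: slow oxidative addition and transmetalation next to the ortho acetal, protodeiodination, and addition of the zinc enolate to the chromone.
- Fallback: it sets out from 7 and replaces the zinc enolate and palladium by a soft stabilised carbanion and copper catalysis (Hurtley-type malonate arylation). Di-tert-butyl malonate, CuI, 2-picolinic acid and Cs2CO3 in dioxane should give the di-tert-butyl arylmalonate F4. Trifluoroacetic acid in CH2Cl2 then strips both esters and the acetal to give the arylmalonic acid F5, which on warming loses CO2 to give 10. Compound 10 closes to the lactone, so the fallback comes back to the route at 11.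

**Further compounds**
F1 | step 9 | (2'S,3S)-5',7'-bis(benzyloxy)-2'-[4-(benzyloxy)phenyl]-5-[5,7-bis(benzyloxy)-4-oxo-4H-chromen-2-yl]-4'-hydroxyspiro[1-benzofuran-3,3'-chroman]-2-one (either epimer at C4', erased on oxidation) | OC1c2c(OCc3ccccc3)cc(OCc3ccccc3)cc2O[C@@H](c2ccc(OCc3ccccc3)cc2)[C@@]21c1cc(-c3cc(=O)c4c(OCc5ccccc5)cc(OCc5ccccc5)cc4o3)ccc1OC2=O
F2 | step 10 | benzyl (2S,3R)-5,7-bis(benzyloxy)-3-{2-(benzyloxy)-5-[5,7-bis(benzyloxy)-4-oxo-4H-chromen-2-yl]phenyl}-2-[4-(benzyloxy)phenyl]-4-oxochromane-3-carboxylate | O=C1c2c(OCc3ccccc3)cc(OCc3ccccc3)cc2O[C@@H](c2ccc(OCc3ccccc3)cc2)[C@]1(C(=O)OCc1ccccc1)c1cc(-c2cc(=O)c3c(OCc4ccccc4)cc(OCc4ccccc4)cc3o2)ccc1OCc1ccccc1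
F3 | step 10 | (2S,3R)-5,7-dihydroxy-3-[5-(5,7-dihydroxy-4-oxo-4H-chromen-2-yl)-2-hydroxyphenyl]-2-(4-hydroxyphenyl)-4-oxochromane-3-carboxylic acid | O=C1c2c(O)cc(O)cc2O[C@@H](c2ccc(O)cc2)[C@]1(C(=O)O)c1cc(-c2cc(=O)c3c(O)cc(O)cc3o2)ccc1O
F4 | step 5 | di-tert-butyl 2-{5-[5,7-bis(benzyloxy)-4-oxo-4H-chromen-2-yl]-2-(methoxymethoxy)phenyl}malonate | CC(C)(C)OC(=O)C(C(=O)OC(C)(C)C)c1cc(-c2cc(=O)c3c(OCc4ccccc4)cc(OCc4ccccc4)cc3o2)ccc1OCOC
F5 | step 5 | 2-{5-[5,7-bis(benzyloxy)-4-oxo-4H-chromen-2-yl]-2-hydroxyphenyl}malonic acid | OC(=O)C(C(=O)O)c1cc(-c2cc(=O)c3c(OCc4ccccc4)cc(OCc4ccccc4)cc3o2)ccc1O
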